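Take one ratio first: the time target needs to halve by loss, over the time the flask stands. Above one, the flask ends before loss has halved the target; below one, loss has done so.

| flask | electrophile | nucleophile | temperature | remark | time |
|---|---|---|---|---|---|
| gamma | 0.10 M | 0.067 M | 25 °C | run made earlier |  |
| epsilon | 0.10 M | 0.20 M | 25 °C | run made earlier |  |
| dusk | 0.10 M | 0.100 M | 65 °C |  | 20 h |
| dawn | 0.10 M | 0.100 M | 25 °C |  | 20 h |
| midnight | 0.025 M | 0.100 M | 25 °C |  | 20 h |
| summer | 0.025 M | 0.100 M | 65 °C |  | 20 h |

| run | time / h | target / % | electrophile / % |
|---|---|---|---|
| gamma | 0.500 | 22.7 | 77.4 |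
| gamma | 1.00 | 28.5 | 71.0 |
| gamma | 2.00 | 32.1 | 65.8 |
| gamma | 4.00 | 37.7 | 62.5 |
| gamma | 8.00 | 43.1 | 56.9 |
| epsilon | 0.500 | 56.3 | 42.8 |
| epsilon | 1.00 | 67.7 | 32.0 |
| epsilon | 2.00 | 74.2 | 25.2 |
| epsilon | 4.00 | 81.1 | 17.4 |
| epsilon | 8.00 | 86.7 | 11.6 |

(readings scatter by 0.5 percentage points)

1. ranking by amount of target, in percent of the electrophile charged, from high to low, at 20 h (dusk / dawn / midnight / summer)
2. the same order at 1.0 h (dusk / dawn / midnight / summer)
3. the amount of target, in percent of the electrophile charged of the flask you put first, at 20 h
4. the amount of target, in percent of the electrophile charged of the flask you put last, at 20 h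

Turn the nucleophile first. By hand, with electrophile and temperature held, more nucleophile should give more target, and the two runs agree: at 8.00 h, gamma has 43.1% with 0.670 equivalents and epsilon has 86.7% with 2.00. But add target and electrophile at that reading. Gamma closes at 100%, while epsilon falls short by 1.7 percentage points, a rough reading, since each figure scatters by 0.5 points. Read the gap as target lost where nucleophile stands in surplus. Spread over epsilon's run at its last target level, it gives, as a reading for epsilon, a loss of 0.00245 /h and a halving time L of 283 h. Divide L by the standing time to get F, 14.1, the crossing ratio.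

Turn the time next. By hand, a longer time looks useful here: epsilon still gains 5.6 points between its last two readings. At 25 °C, L is longer than the standing time, so I expect midnight, with 4.00 equivalents and electrophile as limiting reagent, to finish above dawn, with 1.00.

Turn the temperature last. By hand, heat speeds the making, but the runs show nothing of it, so this part is a guess. F is the factor by which heat must shorten L before loss halves the target within the standing time. Summer has the charge of midnight, and dusk has no surplus of nucleophile by charge. As a guess, I put midnight above summer, without placing summer further.

The forecast differs: summer > midnight > dusk > dawn at 20 h and summer > dusk > midnight > dawn at 1.0 h, with 92% (81% to 98%) for summer and 65% (60% to 70%) for dawn, holding that “heat speeds both reaction and decay”.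

The flasks give midnight > dusk > dawn > summer at 20.0 h and dusk > summer > midnight > dawn at 1.00 h.

    electrophile + nucleophile → acid set free + target (k = 0.270 /M/min, Ea = 52.0 kJ/mol)
    nucleophile + acid set free ⇌ protonated nucleophile, settled at all times (K = 360 /M, ΔH = 10.0 kJ/mol)
    nucleophile + target → over-reaction product (k = 0.00410 /M/min, Ea = 80.0 kJ/mol)
    nucleophile ⇌ dormant form (K = 4.60, k = 0.0120 /min, Ea = 99.0 kJ/mol, ΔH = −89.0 kJ/mol)
    (constants at 25 °C)

Summer ends at 0.199% target and midnight at 93.7%. Summer's electrophile is under 2% of its charge by 0.365 h, and its target falls from 62.9% at 1.00 h to 3.35% at 10.0 h, an average halving time of 2.13 h. L, read in epsilon at 25 °C, is 133 times that, past F, though summer differs from epsilon in charge as well as temperature. A flask like midnight kept at 50 °C holds 82.5% as over-reaction product and 17.5% as target at 20.0 h; taken from the whole charge at the start, its average halving time is about 7.96 h, and the ratio of L to it, past F, is 35.6.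

The data are calculated for substances that don't exist; scatter was added.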